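**Strategy**

Everything rests on breaking the C9–C10 bond of ring B. With ketones placed at C4 (ring A) and C8 (ring B), the ring-fusion hydrogen at C5 and the hydrogen at C9 are both enolisable, so the quaternary C10 with its angular methyl C20 is the only ring stereocentre that a reagent must set. The precursor is therefore an achiral ring A enone (C4=O, C5=C10–CH3) whose C5 arm (C6–C7–C8–C9) ends in a β-keto ester. One enantioselective intramolecular Michael addition forms C9–C10, closes ring B and fixes C10, while C5 and C9 settle by equilibration. The C9 ester then activates C9 for attachment of C11–C13 and is excised.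

Key step: step 5

Remark on numbering: labdane numbering (C1–C20) is used for all bicyclic compounds; β is the face of the C10 methyl, α the opposite face.

Assumption: the quinine-derived amine (step 5) and the ligand enantiomer named (step 14) are taken to give the enantiomers drawn; if the sense of induction is the opposite, the quinidine-derived pseudo-enantiomer or the mirror-image ligand is used.

**Route**

Step 1
Reactants: 1 methyl 5-methoxy-3-oxopentanoate
Product: 2 methyl 3-oxopent-4-enoate
Conditions: TsOH·H2O (2 mol%), hydroquinone (trace), 110 °C, 20 mbar, distilled as formed, used at once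
Reagents that add atoms: none
Why: Acid-catalysed β-elimination of methanol from the β-methoxy ketone (retro-oxa-Michael reaction) is driven to the vinyl ketone by removing the volatile products as they form.

Step 2
Reactants: 2 methyl 3-oxopent-4-enoate; 3 cyclohexane-1,3-dione
Product: 4 methyl 5-(2-hydroxy-6-oxocyclohex-1-en-1-yl)-3-oxopentanoate
Conditions: 3 (1.5 equiv), Et3N (10 mol%), THF, 0 °C to rt, slow addition of 2
Reagents that add atoms: none
Why: Michael addition of C2 of the strongly acidic 1,3-dione to the unhindered vinyl ketone is a standard C-alkylation, and the excess of dione limits double addition.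

Step 3
Reactants: 4 methyl 5-(2-hydroxy-6-oxocyclohex-1-en-1-yl)-3-oxopentanoate
Product: 5 methyl 3-oxo-5-[6-oxo-2-(trifluoromethanesulfonyloxy)cyclohex-1-en-1-yl]pentanoate
Conditions: Tf2O (1.05 equiv), pyridine (1.5 equiv), CH2Cl2, −78 to −20 °C
Reagents that add atoms: trifluoromethanesulfonic anhydride, O=S(=O)(OS(=O)(=O)C(F)(F)F)C(F)(F)F
Why: Enol triflate formation (O-sulfonylation) should occur only at the ring vinylogous acid, which is far more acidic and more enolised than the side-chain β-keto ester, when one equivalent of anhydride is used cold.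

Step 4
Reactants: 5 methyl 3-oxo-5-[6-oxo-2-(trifluoromethanesulfonyloxy)cyclohex-1-en-1-yl]pentanoate
Product: 6 methyl 5-(2-methyl-6-oxocyclohex-1-en-1-yl)-3-oxopentanoate
Conditions: Me4Sn (2 equiv), Pd(PPh3)4 (5 mol%), LiCl (3 equiv), DMF, 60 °C
Reagents that add atoms: tetramethylstannane, C[Sn](C)(C)C
Why: Stille coupling of the electron-poor β-triflyloxy enone transfers the C20 methyl to C10 under neutral conditions, so the β-keto ester is never deprotonated and no racemic closure of 6 is triggered before step 5.

Step 5
Reactants: 6 methyl 5-(2-methyl-6-oxocyclohex-1-en-1-yl)-3-oxopentanoate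
Product: 7 methyl (1R,4aR,8aS)-8a-methyl-2,5-dioxodecahydronaphthalene-1-carboxylate (trans-fused diketo ester)
Conditions: 9-amino-9-deoxy-epi-quinine (20 mol%), CF3CO2H (40 mol%), H2O (5 equiv), toluene, 40 °C
Reagents that add atoms: none
Why: Proposed new method: the primary amine condenses with the C4 ketone of 6 to a ketiminium ion, the protonated quinuclidine hydrogen-bonds the enol of the β-keto ester, and C9 adds to C10 (Michael addition) to give a C4 enamine that hydrolyses to 7 and releases the catalyst, while reversible enamino ester formation at C8 is a resting state that can close the same bond. The closest known reaction types are base-mediated intramolecular Michael additions of β-keto esters to cyclohexenones and cinchona primary-amine iminium catalysis of additions to 3-substituted cyclohexenones that create quaternary centres, whereas a fully substituted 2,3-dialkyl enone has not been shown in this role. Ring B closes in a 6-endo-trig mode with respect to C5=C10 (enolendo for the donor) through a chair-like transition state. C10 is set by the catalyst, which leaves one face of the iminium ion open, and C5 (trans fusion) and C9 (equatorial ester, cis to the C10 methyl) are set thermodynamically by enamine and enol equilibration in the same flask, any cis-fused material being resubjected. The step needs attack at C10 in preference to 1,2-attack at C4 (a six-membered aldol or Knoevenagel closure) and to O-attack by the enol: the three-atom tether C6–C7–C8 holds C9 over C10, C4 carries the bulky ammonium substituent, the adducts at C4 and at oxygen revert in the wet acidic medium, and only the C9–C10 adduct is drained by tautomerisation to the 1,5-diketone. Racemic background closure is held down by the acid cocatalyst and by keeping 6 free of base.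

Step 6
Reactants: 7 methyl (1R,4aR,8aS)-8a-methyl-2,5-dioxodecahydronaphthalene-1-carboxylate
Product: 9 methyl 4-formyl-10β-methyl-8-oxodecalin-9β-carboxylate (C4 epimers), via enol ether 8 (not isolated)
Conditions: MeOCH2PPh3Cl (3.2 equiv), KN(SiMe3)2 (3.0 equiv), THF, 0 °C to rt; then 2 M HCl, THF, rt
Reagents that add atoms: (methoxymethyl)triphenylphosphonium chloride, COC[P+](c1ccccc1)(c1ccccc1)c1ccccc1.[Cl-]; water, O
Why: Wittig methoxymethylenation followed by acid hydrolysis of the enol ether is the standard one-carbon homologation of a ketone to an aldehyde, the first equivalent of ylide turns the β-keto ester into its enolate so that C8 and the ester are shielded, and the C4 configuration of 9 does not matter because step 7 erases it.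

Step 7
Reactants: 9 methyl 4-formyl-10β-methyl-8-oxodecalin-9β-carboxylate (C4 epimers)
Product: 10 methyl 4β-formyl-4α,10β-dimethyl-8-oxodecalin-9β-carboxylate
Conditions: KN(SiMe3)2 (2.1 equiv), THF, −78 °C; MeI (1.1 equiv), −78 to −30 °C; then AcOH
Reagents that add atoms: iodomethane, CI
Why: Enolate alkylation of the bis-enolate should occur at the more basic and less hindered aldehyde enolate in preference to the stabilised β-keto ester enolate, and iodomethane approaches C4 from the equatorial α face away from the axial C10 methyl, so the formyl group ends axial (β) under substrate control.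

Step 8
Reactants: 10 methyl 4β-formyl-4α,10β-dimethyl-8-oxodecalin-9β-carboxylate; 11 but-3-en-2-one
Product: 12 methyl 4β-formyl-4α,10β-dimethyl-8-oxo-9α-(3-oxobutyl)decalin-9β-carboxylate
Conditions: FeCl3·6H2O (5 mol%), 11 (3 equiv), CH2Cl2, rt
Reagents that add atoms: none
Why: Michael addition of the β-keto ester to the vinyl ketone under FeCl3 catalysis is neutral, leaves the non-enolisable aldehyde alone and brings in C11, C12, C13 and C16 at once, and the new C9 centre (attack expected anti to the C10 methyl) does not matter because step 12 erases it.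

Step 9
Reactants: 12 methyl 4β-formyl-4α,10β-dimethyl-8-oxo-9α-(3-oxobutyl)decalin-9β-carboxylate
Product: 13 9β-(methoxycarbonyl)-4α,10β-dimethyl-8-oxo-9α-(3-oxobutyl)decalin-4β-carboxylic acid
Conditions: NaClO2, NaH2PO4, 2-methylbut-2-ene, t-BuOH/H2O, 0 °C to rt
Reagents that add atoms: sodium chlorite, [Na+].[O-]Cl=O
Why: Pinnick oxidation converts the hindered aldehyde into the acid without touching ketones or esters, and because C9 is now quaternary no enol is available for chlorination by the hypochlorite that the alkene scavenger removes.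

Step 10
Reactants: 13 9β-(methoxycarbonyl)-4α,10β-dimethyl-8-oxo-9α-(3-oxobutyl)decalin-4β-carboxylic acid
Product: 14 dimethyl 4α,10β-dimethyl-8-oxo-9α-(3-oxobutyl)decalin-4β,9β-dicarboxylate
Conditions: MeI, KHCO3, DMF, rt
Reagents that add atoms: iodomethane, CI
Why: Carboxylate alkylation (SN2 on iodomethane) esterifies the hindered axial acid without attack at its carbonyl carbon, and hydrogencarbonate is too weak a base to enolise the ketones.

Step 11
Reactants: 14 dimethyl 4α,10β-dimethyl-8-oxo-9α-(3-oxobutyl)decalin-4β,9β-dicarboxylate; 15 trimethyl phosphonoacetate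
Product: 16 dimethyl 9α-[(3E)-5-methoxy-3-methyl-5-oxopent-3-en-1-yl]-4α,10β-dimethyl-8-oxodecalin-4β,9β-dicarboxylate
Conditions: 15 (1.5 equiv), NaH (1.4 equiv), THF, 0 to 40 °C; (E) isomer separated by chromatography
Reagents that add atoms: none
Why: Horner–Wadsworth–Emmons olefination should occur only at the C13 methyl ketone because the C8 ketone is flanked by the quaternary C9, and the stabilised phosphonate anion favours the (E)-enoate, the minor (Z) isomer being removed because it would lead to the C13 epimer.

Step 12
Reactants: 16 dimethyl 9α-[(3E)-5-methoxy-3-methyl-5-oxopent-3-en-1-yl]-4α,10β-dimethyl-8-oxodecalin-4β,9β-dicarboxylate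
Product: 17 dimethyl (13E)-8-oxo-17-norlabd-13-ene-15,19-dioate
Conditions: LiCl (4 equiv), H2O (2 equiv), DMSO, 150 °C
Reagents that add atoms: none
Why: Krapcho dealkoxycarbonylation removes only the activated β-keto ester (chloride attacks its methyl group and the β-keto carboxylate loses CO2), and protonation of the enol from the α face, backed by equilibration, places the side chain equatorial at C9 (9α-H) under substrate and thermodynamic control.

Step 13
Reactants: 17 dimethyl (13E)-8-oxo-17-norlabd-13-ene-15,19-dioate
Product: 18 dimethyl (13E)-labda-8(17),13-diene-15,19-dioate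
Conditions: Zn, CH2Br2, TiCl4, THF, 0 °C; then 17, CH2Cl2, rt
Reagents that add atoms: dibromomethane, BrCBr
Why: Takai–Lombardo methylenation is non-basic and selective for ketones over esters, so C9 does not epimerise and the (E)-enoate neither isomerises nor deconjugates.

Step 14
Reactants: 18 dimethyl (13E)-labda-8(17),13-diene-15,19-dioate
Product: 20 dimethyl (13R)-13-hydroxylabd-8(17)-ene-15,19-dioate, via C13 boronate 19 (not isolated)
Conditions: B2pin2 (1.2 equiv), CuCl (5 mol%), NaOtBu (10 mol%), (R)-1-[(SP)-2-(diphenylphosphino)ferrocenyl]ethyldicyclohexylphosphine (6 mol%), MeOH (2 equiv), THF, rt; then NaBO3·4H2O, THF/H2O, rt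
Reagents that add atoms: bis(pinacolato)diboron, CC1(C)OB(OC1(C)C)B1OC(C)(C)C(C)(C)O1 (boron of 19); sodium perborate, [Na+].[Na+].O[B-]1(O)OO[B-](O)(O)OO1 (oxygen at C13 of 20)
Why: Copper-catalysed asymmetric conjugate borylation of the β,β-disubstituted (E)-enoate followed by stereoretentive oxidation of the C–B bond gives the tertiary β-hydroxy ester, with the chiral bisphosphine–copper boryl complex delivering boron to the Re face of C13 (catalyst control, remote from the ring stereocentres) and the unactivated exocyclic alkene left alone.

Step 15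
Reactants: 20 dimethyl (13R)-13-hydroxylabd-8(17)-ene-15,19-dioate
Product: 21 (4S,5R,9S,10R,13R)-13-hydroxylabd-8(17)-ene-15,19-dioic acid
Conditions: n-PrSLi (from n-PrSH and n-BuLi, 6 equiv), HMPA, rt; then dil. HCl to pH 3, 0 °C
Reagents that add atoms: none
Why: Thiolate SN2 dealkylation cleaves both methyl esters at their methyl groups, which is the mode that works at rt for the axial neopentyl C19 ester, and it avoids the strong acid or base that would cyclise or dehydrate the tertiary alcohol next to the exocyclic alkene.

**Compound list**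

1 | methyl 5-methoxy-3-oxopentanoate | COCCC(=O)CC(=O)OC | starting material
2 | methyl 3-oxopent-4-enoate | C=CC(=O)CC(=O)OC | intermediate
3 | cyclohexane-1,3-dione | O=C1CCCC(=O)C1 | starting material
4 | methyl 5-(2-hydroxy-6-oxocyclohex-1-en-1-yl)-3-oxopentanoate (enol form of the 2-substituted dione) | COC(=O)CC(=O)CCC1=C(O)CCCC1=O | intermediate
5 | methyl 3-oxo-5-[6-oxo-2-(trifluoromethanesulfonyloxy)cyclohex-1-en-1-yl]pentanoate | COC(=O)CC(=O)CCC1=C(OS(=O)(=O)C(F)(F)F)CCCC1=O | intermediate
6 | methyl 5-(2-methyl-6-oxocyclohex-1-en-1-yl)-3-oxopentanoate | CC1=C(CCC(=O)CC(=O)OC)C(=O)CCC1 | intermediate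
7 | methyl (1R,4aR,8aS)-8a-methyl-2,5-dioxodecahydronaphthalene-1-carboxylate; labdane numbering: 4,8-dioxo, 5α-H, 9α-H, 9β-CO2Me, 10β-CH3, trans-fused | O=C1CC[C@@H]2[C@](C)(CCCC2=O)[C@H]1C(=O)OC | intermediate
8 | methyl 4-(methoxymethylidene)-10β-methyl-8-oxo-5α,9α-H-decalin-9β-carboxylate (E/Z mixture; formed in the flask) | O=C1CC[C@@H]2[C@](C)(CCCC2=COC)[C@H]1C(=O)OC | intermediate
9 | methyl 4-formyl-10β-methyl-8-oxo-5α,9α-H-decalin-9β-carboxylate (mixture of C4 epimers) | O=C1CC[C@@H]2[C@](C)(CCCC2C=O)[C@H]1C(=O)OC | intermediate
10 | methyl 4β-formyl-4α,10β-dimethyl-8-oxo-5α,9α-H-decalin-9β-carboxylate | O=C1CC[C@@H]2[C@](C)(CCC[C@]2(C)C=O)[C@H]1C(=O)OC | intermediate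
11 | but-3-en-2-one (methyl vinyl ketone) | C=CC(C)=O | starting material
12 | methyl 4β-formyl-4α,10β-dimethyl-8-oxo-9α-(3-oxobutyl)-5α-H-decalin-9β-carboxylate | O=C1CC[C@@H]2[C@](C)(CCC[C@]2(C)C=O)[C@@]1(CCC(C)=O)C(=O)OC | intermediate
13 | 9β-(methoxycarbonyl)-4α,10β-dimethyl-8-oxo-9α-(3-oxobutyl)-5α-H-decalin-4β-carboxylic acid | O=C1CC[C@@H]2[C@](C)(CCC[C@]2(C)C(=O)O)[C@@]1(CCC(C)=O)C(=O)OC | intermediate
14 | dimethyl 4α,10β-dimethyl-8-oxo-9α-(3-oxobutyl)-5α-H-decalin-4β,9β-dicarboxylate | O=C1CC[C@@H]2[C@](C)(CCC[C@]2(C)C(=O)OC)[C@@]1(CCC(C)=O)C(=O)OC | intermediate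
15 | trimethyl phosphonoacetate (methyl 2-(dimethoxyphosphoryl)acetate) | COC(=O)CP(=O)(OC)OC | starting material
16 | dimethyl 9α-[(3E)-5-methoxy-3-methyl-5-oxopent-3-en-1-yl]-4α,10β-dimethyl-8-oxo-5α-H-decalin-4β,9β-dicarboxylate | O=C1CC[C@@H]2[C@](C)(CCC[C@]2(C)C(=O)OC)[C@@]1(CC/C(C)=C/C(=O)OC)C(=O)OC | intermediate
17 | dimethyl (13E)-8-oxo-17-norlabd-13-ene-15,19-dioate (5α-H, 9α-H, 10β-CH3, 4β-CO2Me) | O=C1CC[C@@H]2[C@](C)(CCC[C@]2(C)C(=O)OC)[C@H]1CC/C(C)=C/C(=O)OC | intermediate
18 | dimethyl (13E)-labda-8(17),13-diene-15,19-dioate | C=C1CC[C@@H]2[C@](C)(CCC[C@]2(C)C(=O)OC)[C@H]1CC/C(C)=C/C(=O)OC | intermediate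
19 | dimethyl (13S)-13-(4,4,5,5-tetramethyl-1,3,2-dioxaborolan-2-yl)labd-8(17)-ene-15,19-dioate (formed in the flask) | C=C1CC[C@@H]2[C@](C)(CCC[C@]2(C)C(=O)OC)[C@H]1CC[C@@](C)(B3OC(C)(C)C(C)(C)O3)CC(=O)OC | intermediate
20 | dimethyl (13R)-13-hydroxylabd-8(17)-ene-15,19-dioate | C=C1CC[C@@H]2[C@](C)(CCC[C@]2(C)C(=O)OC)[C@H]1CC[C@@](C)(O)CC(=O)OC | intermediate
21 | (4S,5R,9S,10R,13R)-13-hydroxylabd-8(17)-ene-15,19-dioic acid | C=C1CC[C@@H]2[C@](C)(CCC[C@]2(C)C(=O)O)[C@H]1CC[C@@](C)(O)CC(=O)O | target

**Count and risks**

Total step count: 15. Longest linear sequence: 15 steps (from 1 to 21; 3, 11 and 15 are bought).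

Steps most likely to fail:

Step 5 (key step, proposed new method). Iminium formation at the fully substituted enone may be too slow for turnover, ring closure may divert to C4, or the discrimination between the two faces of C10 may be poor. The fallback uses known chemistry and sets out from 6: ring B is closed with an achiral base (Cs2CO3, catalytic, MeCN, rt), the known intramolecular Michael addition of a β-keto ester to a cyclohexenone. After the same equilibration at C5 and C9 this gives 7 together with its mirror image, the enantiomer of 7 F1. The two are separated by preparative chromatography on a chiral stationary phase, and the route is rejoined at 7.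

Step 8. Bond formation at C9, which lies between the C8 ketone and the quaternary C10, may be so slow that 11 polymerises or the adduct reverts. The fallback sets out from 10 and replaces conjugate addition by alkylation (Wichterle reaction): the enolate of the β-keto ester (K2CO3, NaI, DMF) is alkylated with 1,3-dichlorobut-2-ene, an allylic halide that reacts with hindered enolates by SN2 displacement, to give methyl 9α-(3-chlorobut-2-en-1-yl)-4β-formyl-4α,10β-dimethyl-8-oxodecalin-9β-carboxylate F2. Hydrolysis of the vinyl chloride (Hg(OCOCF3)2, MeNO2/H2O, or cold concentrated H2SO4) gives the methyl ketone, and the route is rejoined at 12.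

Step 7. The single equivalent of iodomethane may be shared between the two enolates, giving methylation at C9 or at the enol oxygen of the β-keto ester. The fallback sets out from 9 and masks the β-keto ester first: MOMCl and i-Pr2NEt in CH2Cl2 give the methoxymethyl enol ether of 9 F3. The aldehyde, now the only acidic site, is methylated with KOtBu and MeI (THF, 0 °C) to the 4α-methyl-4β-formyl enol ether F4. 2 M HCl in THF removes the enol ether, and the route is rejoined at 10.

**Further compounds**

F1 | step 5 | enantiomer of 7, methyl (1S,4aS,8aR)-8a-methyl-2,5-dioxodecahydronaphthalene-1-carboxylate | O=C1CC[C@H]2[C@@](C)(CCCC2=O)[C@@H]1C(=O)OC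
F2 | step 8 | methyl 9α-(3-chlorobut-2-en-1-yl)-4β-formyl-4α,10β-dimethyl-8-oxo-5α-H-decalin-9β-carboxylate (alkene isomers) | O=C1CC[C@@H]2[C@](C)(CCC[C@]2(C)C=O)[C@@]1(CC=C(C)Cl)C(=O)OC
F3 | step 7 | methyl 4-formyl-8-(methoxymethoxy)-10β-methyl-5α-H-decal-8-ene-9-carboxylate (methoxymethyl enol ether of 9; C4 epimers) | COCOC=1CC[C@@H]2[C@](C)(CCCC2C=O)C=1C(=O)OC
F4 | step 7 | methyl 4β-formyl-8-(methoxymethoxy)-4α,10β-dimethyl-5α-H-decal-8-ene-9-carboxylate | COCOC=1CC[C@@H]2[C@](C)(CCC[C@]2(C)C=O)C=1C(=O)OC
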